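**Plan**
Numbering: dienone ring C1 (C=O), C2 (allyl), C3 (H), C4 (quaternary, OMe), C5 (OMe), C6 (H). Side chain: C8 (CHMe, on C4) and C7 (ArCH2).
Enabling feature: in the cyclohexa-2,5-dienone ring, C5(OMe)=C6H–C1(=O) is a vinylogous methyl ester. C5–OMe is therefore read as a methyl ester on C4, and C6–C1 as the ketene-type C2 unit Ph3P=C=C=O. C1 and C4 are cis on C2=C3, so a (Z)-alkenyl metal at C2 brings the ylide within reach of the ester.
Cuts, in order: phenol O–Si; C5=C6 together with C1–C2 (ring opens to an acyclic (Z)-iodo-diene ester plus the C2 unit); C2–I/C3–H (back to the alkyne); C4O–CH3; C3–C4 (alkyne + α-keto ester); C4–C5; C7–aryl.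
Forward: aryl–C7, then C4–C5, then C3–C4, then alkyne to (Z)-alkenyl iodide. The only new ring (the dienone) is then closed in one flask, followed by desilylation. The guaiacyl ring is bought.
Stereochemistry: C8 comes from a chiral-pool bromide. C4 comes from a catalyst-controlled, Felkin–Anh-matched alkynylation of the keto ester. The Z geometry comes from trans-hydrosilylation and retentive iododesilylation. Neither centre is touched afterwards.

Key step: step 10

Assumption: the (S,S) antipode of the Phebox ligand (Phebox = 2,6-bis(oxazolin-2-yl)phenyl) is taken to deliver the alkynyl group to the Si face of the keto ester. If the sense is the reverse, the (R,R) antipode is used.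

Step 1
Reactants: 1 4-bromo-2-methoxyphenol
Product: 2 (4-bromo-2-methoxyphenoxy)triisopropylsilane
Conditions: TIPSCl (1.1 equiv), imidazole (2 equiv), DMF, rt
Reagents that add atoms: chlorotriisopropylsilane, CC(C)[Si](Cl)(C(C)C)C(C)C
Why: Imidazole-promoted silyl ether formation masks the phenol with a group that should withstand organometallic reagents, ozone and methyl triflate yet falls to fluoride; no stereocentre is involved.

Step 2
Reactants: 2 (4-bromo-2-methoxyphenoxy)triisopropylsilane, 3 methyl (2S)-3-bromo-2-methylpropanoate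
Product: 5 methyl (2R)-3-[3-methoxy-4-(triisopropylsilyloxy)phenyl]-2-methylpropanoate, via alkylzinc bromide 4 (not isolated)
Conditions: 3, Zn dust, LiCl, THF, 40 °C; then 2, Pd(OAc)2 (2 mol %), SPhos (4 mol %), THF, 50 °C
Reagents that add atoms: none
Why: Negishi coupling: zinc insertion into the primary C–Br bond and the neutral coupling leave the adjacent centre untouched, so C8 is carried over from 3 (S becomes R only through the change in CIP ranking), and the bulky biarylphosphine should favour reductive elimination over β-hydride loss.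

Step 3
Reactants: 5 methyl (2R)-3-[3-methoxy-4-(triisopropylsilyloxy)phenyl]-2-methylpropanoate
Product: 6 (2R)-N-methoxy-3-[3-methoxy-4-(triisopropylsilyloxy)phenyl]-N,2-dimethylpropanamide
Conditions: MeNH(OMe)·HCl (1.5 equiv), iPrMgCl (3 equiv), THF, −20 °C
Reagents that add atoms: N,O-dimethylhydroxylamine hydrochloride, CNOC.Cl
Why: Ester aminolysis by the magnesium amide gives the Weinreb amide, and at low temperature it should proceed faster than enolisation, so C8 keeps its configuration.

Step 4
Reactants: 6 (2R)-N-methoxy-3-[3-methoxy-4-(triisopropylsilyloxy)phenyl]-N,2-dimethylpropanamide, 7 methoxyethene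
Product: 9 (4R)-2-methoxy-5-[3-methoxy-4-(triisopropylsilyloxy)phenyl]-4-methylpent-1-en-3-one, via 1-methoxyvinyllithium 8 (not isolated)
Conditions: 7 (3 equiv), tBuLi (2 equiv), THF, −78 to 0 °C; then 6, −78 °C; H2O
Reagents that add atoms: none
Why: Weinreb ketone synthesis with an α-metallated enol ether: the chelated tetrahedral adduct stops the reaction at the ketone stage and shields C8–H, and the reagent brings in C5 already bearing the methoxy group that ends up on the ring.

Step 5
Reactants: 9 (4R)-2-methoxy-5-[3-methoxy-4-(triisopropylsilyloxy)phenyl]-4-methylpent-1-en-3-one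
Product: 10 methyl (3R)-4-[3-methoxy-4-(triisopropylsilyloxy)phenyl]-3-methyl-2-oxobutanoate
Conditions: O3, CH2Cl2, −78 °C (Sudan Red 7B end point); Me2S, −78 °C to rt
Reagents that add atoms: ozone, [O-][O+]=O
Why: Ozonolysis of the enol ether C=C turns C(OMe)=CH2 into the methyl ester, and the indicator-controlled dose should spare the arene while the neutral work-up spares C8.

Step 6
Reactants: 10 methyl (3R)-4-[3-methoxy-4-(triisopropylsilyloxy)phenyl]-3-methyl-2-oxobutanoate, 11 pent-1-en-4-yne
Product: 12 methyl (2S)-2-hydroxy-2-{(2R)-1-[3-methoxy-4-(triisopropylsilyloxy)phenyl]propan-2-yl}hept-6-en-3-ynoate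
Conditions: (S,S)-(iPr-Phebox)Rh(OAc)2(H2O) (5 mol %), 11 (2 equiv), Et2O, 25 °C
Reagents that add atoms: none
Why: Catalytic enantioselective alkynylation of an α-keto ester: the rhodium acetylide formed from 11 adds to the Si face of the two-point-bound ketone, so the ligand sets C4 as S, the Felkin–Anh preference of (R)-C8 (attack anti to CH2Ar, past H) points the same way, and the base-free medium spares the epimerisable C8–H.

Step 7
Reactants: 12 methyl (2S)-2-hydroxy-2-{(2R)-1-[3-methoxy-4-(triisopropylsilyloxy)phenyl]propan-2-yl}hept-6-en-3-ynoate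
Product: 13 methyl (2S)-2-methoxy-2-{(2R)-1-[3-methoxy-4-(triisopropylsilyloxy)phenyl]propan-2-yl}hept-6-en-3-ynoate
Conditions: MeOTf (4 equiv), 2,6-di-tert-butyl-4-methylpyridine (5 equiv), CH2Cl2, 40 °C
Reagents that add atoms: methyl trifluoromethanesulfonate, COS(=O)(=O)C(F)(F)F
Why: O-alkylation of the hindered tertiary alcohol with a hard methylating agent and a non-nucleophilic pyridine base forms no alkoxide, which should prevent retro-alkynylation and isomerisation of the skipped enyne; the C4–O bond is not broken, so the configuration stays.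

Step 8
Reactants: 13 methyl (2S)-2-methoxy-2-{(2R)-1-[3-methoxy-4-(triisopropylsilyloxy)phenyl]propan-2-yl}hept-6-en-3-ynoate
Product: 14 methyl (2S,3Z)-2-methoxy-2-{(2R)-1-[3-methoxy-4-(triisopropylsilyloxy)phenyl]propan-2-yl}-4-(triethylsilyl)hepta-3,6-dienoate
Conditions: Et3SiH (1.2 equiv), [Cp*Ru(MeCN)3]PF6 (3 mol %), CH2Cl2, 0 °C to rt
Reagents that add atoms: triethylsilane, CC[SiH](CC)CC
Why: Ruthenium-catalysed trans-hydrosilylation of an internal alkyne: H and Si add to opposite faces, silicon goes to the alkyne carbon remote from the oxygenated quaternary propargylic centre, so Si ends on C2 cis to C4, and the terminal alkene should react far more slowly.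

Step 9
Reactants: 14 methyl (2S,3Z)-2-methoxy-2-{(2R)-1-[3-methoxy-4-(triisopropylsilyloxy)phenyl]propan-2-yl}-4-(triethylsilyl)hepta-3,6-dienoate
Product: 15 methyl (2S,3Z)-4-iodo-2-methoxy-2-{(2R)-1-[3-methoxy-4-(triisopropylsilyloxy)phenyl]propan-2-yl}hepta-3,6-dienoate
Conditions: NIS (1.2 equiv), 2,6-lutidine (1 equiv), (CF3)2CHOH, 0 °C, dark
Reagents that add atoms: N-iodosuccinimide, O=C1CCC(=O)N1I
Why: Iododesilylation (ipso substitution through the β-silyl cation) in hexafluoroisopropanol proceeds with retention of alkene geometry, and the buffer should suppress acid-catalysed iodination of the arene.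

Step 10
Reactants: 15 methyl (2S,3Z)-4-iodo-2-methoxy-2-{(2R)-1-[3-methoxy-4-(triisopropylsilyloxy)phenyl]propan-2-yl}hepta-3,6-dienoate, 16 (triphenylphosphoranylidene)ketene
Product: 20 (4S)-4,5-dimethoxy-4-{(2R)-1-[3-methoxy-4-(triisopropylsilyloxy)phenyl]propan-2-yl}-2-(prop-2-en-1-yl)cyclohexa-2,5-dien-1-one, via alkenylmagnesium chloride 17 (not isolated), via magnesiated ylide adduct 18 (not isolated), via keto ylide 19 (not isolated)
Conditions: iPrMgCl·LiCl (1.1 equiv), THF, −40 °C; 16 (1.2 equiv), −40 to −10 °C; Et3N·HCl (1.1 equiv), −40 °C to rt; THF replaced by toluene, 110 °C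
Reagents that add atoms: none
Why: Proposed new method: iodine–magnesium exchange with retention gives the (Z)-alkenylmagnesium 17 (chelated by the C4 methoxy group, ester tolerated at −40 °C), whose carbanion adds to the carbonyl carbon of cumulene 16 to form C1–C2, a step that is the microscopic reverse of the alkoxide loss by which 16 arises from a metallated ester ylide but is irreversible for a carbon nucleophile, and one equivalent of Et3N·HCl turns adduct 18 into the neutral keto-stabilised ylide 19. On heating, ylide carbon C6 attacks ester carbonyl C5 (6-exo-trig, through a bicyclic oxaphosphetane) and cycloreversion expels Ph3P=O, which creates C5=C6 and closes the six-membered ring. The closest known reaction types are the domino addition–intramolecular Wittig olefination of α-hydroxy esters with 16 that gives tetronates (O–H in place of C–Mg as the nucleophile) and the chromone synthesis by intramolecular Wittig reaction of keto ylides with aryl esters. No stereocentre is formed: C4 and C8 are spectators, and the ring alkene C2=C3 inherits the Z geometry of 15, which alone lets C6 reach C5. The selectivity needed is olefination rather than acyl substitution (loss of methoxide to a diacyl ylide), and it should be secured by protonating 18 cold before it can cyclise, by the absence of base in the thermal stage, and by the α-methoxy activation of the ester together with the gem-disubstitution at C4. Because the ester methoxy group stays on C5, the hindered vinylogous ester forms as the only regioisomer, which O-methylation of the corresponding 1,3-dione would not deliver.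

Step 11
Reactants: 20 (4S)-4,5-dimethoxy-4-{(2R)-1-[3-methoxy-4-(triisopropylsilyloxy)phenyl]propan-2-yl}-2-(prop-2-en-1-yl)cyclohexa-2,5-dien-1-one
Product: 21 (4S)-4-[(2R)-1-(4-hydroxy-3-methoxyphenyl)propan-2-yl]-4,5-dimethoxy-2-(prop-2-en-1-yl)cyclohexa-2,5-dien-1-one
Conditions: TBAF (1.1 equiv), AcOH (1.1 equiv), THF, 0 °C
Reagents that add atoms: none
Why: Fluoride-induced cleavage of the aryl silyl ether, with acetic acid buffering so that no free phenoxide adds to the dienone; the vinylogous ester, the allyl group and both stereocentres should stay untouched.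

**Compound list**
1 | 4-bromo-2-methoxyphenol | COc1cc(Br)ccc1O | starting material
2 | (4-bromo-2-methoxyphenoxy)triisopropylsilane | COc1cc(Br)ccc1O[Si](C(C)C)(C(C)C)C(C)C | intermediate
3 | methyl (2S)-3-bromo-2-methylpropanoate | COC(=O)[C@H](C)CBr | starting material
4 | [(2S)-3-methoxy-2-methyl-3-oxopropyl]zinc bromide | COC(=O)[C@H](C)C[Zn]Br | intermediate
5 | methyl (2R)-3-[3-methoxy-4-(triisopropylsilyloxy)phenyl]-2-methylpropanoate | COC(=O)[C@H](C)Cc1ccc(O[Si](C(C)C)(C(C)C)C(C)C)c(OC)c1 | intermediate
6 | (2R)-N-methoxy-3-[3-methoxy-4-(triisopropylsilyloxy)phenyl]-N,2-dimethylpropanamide | CON(C)C(=O)[C@H](C)Cc1ccc(O[Si](C(C)C)(C(C)C)C(C)C)c(OC)c1 | intermediate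
7 | methoxyethene (methyl vinyl ether) | C=COC | starting material
8 | (1-methoxyethenyl)lithium | [Li]C(=C)OC | intermediate
9 | (4R)-2-methoxy-5-[3-methoxy-4-(triisopropylsilyloxy)phenyl]-4-methylpent-1-en-3-one | C=C(OC)C(=O)[C@H](C)Cc1ccc(O[Si](C(C)C)(C(C)C)C(C)C)c(OC)c1 | intermediate
10 | methyl (3R)-4-[3-methoxy-4-(triisopropylsilyloxy)phenyl]-3-methyl-2-oxobutanoate | COC(=O)C(=O)[C@H](C)Cc1ccc(O[Si](C(C)C)(C(C)C)C(C)C)c(OC)c1 | intermediate
11 | pent-1-en-4-yne | C=CCC#C | starting material
12 | methyl (2S)-2-hydroxy-2-{(2R)-1-[3-methoxy-4-(triisopropylsilyloxy)phenyl]propan-2-yl}hept-6-en-3-ynoate | C=CCC#C[C@@](O)([C@H](C)Cc1ccc(O[Si](C(C)C)(C(C)C)C(C)C)c(OC)c1)C(=O)OC | intermediate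
13 | methyl (2S)-2-methoxy-2-{(2R)-1-[3-methoxy-4-(triisopropylsilyloxy)phenyl]propan-2-yl}hept-6-en-3-ynoate | C=CCC#C[C@@](OC)([C@H](C)Cc1ccc(O[Si](C(C)C)(C(C)C)C(C)C)c(OC)c1)C(=O)OC | intermediate
14 | methyl (2S,3Z)-2-methoxy-2-{(2R)-1-[3-methoxy-4-(triisopropylsilyloxy)phenyl]propan-2-yl}-4-(triethylsilyl)hepta-3,6-dienoate | C=CC/C([Si](CC)(CC)CC)=C/[C@@](OC)([C@H](C)Cc1ccc(O[Si](C(C)C)(C(C)C)C(C)C)c(OC)c1)C(=O)OC | intermediate
15 | methyl (2S,3Z)-4-iodo-2-methoxy-2-{(2R)-1-[3-methoxy-4-(triisopropylsilyloxy)phenyl]propan-2-yl}hepta-3,6-dienoate | C=CC/C(I)=C/[C@@](OC)([C@H](C)Cc1ccc(O[Si](C(C)C)(C(C)C)C(C)C)c(OC)c1)C(=O)OC | intermediate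
16 | (triphenylphosphoranylidene)ketene | O=C=C=P(c1ccccc1)(c1ccccc1)c1ccccc1 | starting material
17 | (Z)-alkenylmagnesium chloride derived from 15 (Mg on C2, cis to C4) | C=CC/C([Mg]Cl)=C/[C@@](OC)([C@H](C)Cc1ccc(O[Si](C(C)C)(C(C)C)C(C)C)c(OC)c1)C(=O)OC | intermediate
18 | chloromagnesium enolate of the metallated keto ylide (adduct of 17 and 16) | C=CC/C(=C/[C@@](OC)([C@H](C)Cc1ccc(O[Si](C(C)C)(C(C)C)C(C)C)c(OC)c1)C(=O)OC)C(O[Mg]Cl)=C=P(c1ccccc1)(c1ccccc1)c1ccccc1 | intermediate
19 | methyl (2S,3Z)-2-methoxy-2-{(2R)-1-[3-methoxy-4-(triisopropylsilyloxy)phenyl]propan-2-yl}-4-[(triphenylphosphoranylidene)acetyl]hepta-3,6-dienoate | C=CC/C(=C/[C@@](OC)([C@H](C)Cc1ccc(O[Si](C(C)C)(C(C)C)C(C)C)c(OC)c1)C(=O)OC)C(=O)C=P(c1ccccc1)(c1ccccc1)c1ccccc1 | intermediate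
20 | (4S)-4,5-dimethoxy-4-{(2R)-1-[3-methoxy-4-(triisopropylsilyloxy)phenyl]propan-2-yl}-2-(prop-2-en-1-yl)cyclohexa-2,5-dien-1-one | C=CCC1=C[C@@](OC)([C@H](C)Cc2ccc(O[Si](C(C)C)(C(C)C)C(C)C)c(OC)c2)C(OC)=CC1=O | intermediate
21 | (4S)-4-[(2R)-1-(4-hydroxy-3-methoxyphenyl)propan-2-yl]-4,5-dimethoxy-2-(prop-2-en-1-yl)cyclohexa-2,5-dien-1-one | C=CCC1=C[C@@](OC)([C@H](C)Cc2ccc(O)c(OC)c2)C(OC)=CC1=O | target

Total step count: 11. Longest linear sequence: 11 steps (1 to 21).

**Steps most likely to fail**

Step 10 (Proposed new method).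
- What may go wrong: addition of the alkenylmagnesium to the electron-rich cumulene may be too slow. The metallated adduct may close the ring by acyl substitution, losing methoxide, before it is protonated. The Grignard species may also attack the ester.
- Fallback: it sets out from 15 and comes back at 19, and it builds the same ylide stepwise by known reactions. Stille coupling of 15 with tributyl(1-ethoxyvinyl)stannane (PdCl2(PPh3)2, toluene, 80 °C) gives the 2-ethoxydiene F1. NBS (1.0 equiv) in THF–H2O at 0 °C converts the enol ether into the bromomethyl ketone F2. PPh3 in toluene at rt gives the phosphonium bromide F3. Aqueous Na2CO3/CH2Cl2 liberates keto ylide 19, which is heated in toluene as in step 10 to give 20.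

Step 6.
- What may go wrong: the addition may be sluggish at the α-branched ketone. Facial selectivity may be poor. C8 may epimerise while the keto ester waits.
- Fallback: it sets out from 10 and 11 and comes back at 12, and it moves stereocontrol from the catalyst to the substrate. Compound 11 is deprotonated with nBuLi (THF, −78 °C) to the lithium acetylide F4 and transmetallated with ClTi(OiPr)3 to the titanium acetylide F5. This bulky, non-chelating nucleophile adds only to the ketone of 10 at −78 °C and follows the Felkin–Anh model, which favours the same (2S) epimer. Because C8 is fixed, the C4 epimers are diastereomers and are separated by chromatography at the stage of 12.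

Step 9.
- What may go wrong: electrophilic iodination of the electron-rich arene or iodofunctionalisation of the terminal alkene may compete. Ipso attack may be slow at the crowded vinylsilane, with erosion of geometry.
- Fallback: it sets out from 13 and comes back at 15, and it changes the handle from silicon to tin so that only molecular iodine is needed. Ruthenium-catalysed trans-hydrostannation of 13 (Bu3SnH, [Cp*Ru(MeCN)3]PF6, CH2Cl2, rt) gives the (Z)-alkenylstannane F6, where the bulk of C4 should again send the metal to C2. Tin–iodine exchange with I2 in CH2Cl2 at −78 °C proceeds with retention, leaves arene and alkene alone, and gives 15.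

**Further compounds**
F1 | step 10 | methyl (2S,3Z)-4-(1-ethoxyethenyl)-2-methoxy-2-{(2R)-1-[3-methoxy-4-(triisopropylsilyloxy)phenyl]propan-2-yl}hepta-3,6-dienoate | C=CC/C(=C/[C@@](OC)([C@H](C)Cc1ccc(O[Si](C(C)C)(C(C)C)C(C)C)c(OC)c1)C(=O)OC)C(=C)OCC
F2 | step 10 | methyl (2S,3Z)-4-(bromoacetyl)-2-methoxy-2-{(2R)-1-[3-methoxy-4-(triisopropylsilyloxy)phenyl]propan-2-yl}hepta-3,6-dienoate | C=CC/C(=C/[C@@](OC)([C@H](C)Cc1ccc(O[Si](C(C)C)(C(C)C)C(C)C)c(OC)c1)C(=O)OC)C(=O)CBr
F3 | step 10 | triphenylphosphonium bromide derived from F2 | C=CC/C(=C/[C@@](OC)([C@H](C)Cc1ccc(O[Si](C(C)C)(C(C)C)C(C)C)c(OC)c1)C(=O)OC)C(=O)C[P+](c1ccccc1)(c1ccccc1)c1ccccc1.[Br-]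
F4 | step 6 | lithium pent-4-en-1-yn-1-ide | [Li]C#CCC=C
F5 | step 6 | (pent-4-en-1-yn-1-yl)triisopropoxytitanium | C=CCC#C[Ti](OC(C)C)(OC(C)C)OC(C)C
F6 | step 9 | methyl (2S,3Z)-2-methoxy-2-{(2R)-1-[3-methoxy-4-(triisopropylsilyloxy)phenyl]propan-2-yl}-4-(tributylstannyl)hepta-3,6-dienoate | C=CC/C([Sn](CCCC)(CCCC)CCCC)=C/[C@@](OC)([C@H](C)Cc1ccc(O[Si](C(C)C)(C(C)C)C(C)C)c(OC)c1)C(=O)OC
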